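## Structural features

Ocophyllal B (10) is an achiral 2-aryl-3-methylbenzofuran neolignan. A benzo ring and a furan ring are fused along C3a–C7a; C2 carries a 3,4,5-trimethoxyphenyl ring through the C2–C1' bond, C3 a methyl group, C5 a formyl group and C7 a methoxy group. There is no stereocentre, so no stereocentres stand next to each other and no configuration has to be set or preserved. The fragile groups are the aryl aldehyde (an electrophile toward enolates and easily oxidised), the four aryl methyl ethers (at risk with strong Lewis acids) and the electron-rich C2=C3 bond of the furan (at risk with oxidants and strong electrophiles). The real difficulty is regiochemical: the furan ring is fully substituted, and on the benzo ring the oxygen-bearing C7a must sit next to the C7 methoxy carbon and para to the C5 formyl carbon, with C3a as its other neighbour. The key step exploits two features together. O1–C2=C3, with its aryl and methyl substituents, is the enol form of an aryl ethyl ketone (4), and C3a and C7a are adjacent arene carbons that can carry two leaving groups of different reactivity. In 5-iodovanillin (5) the hydroxyl, iodo, methoxy and formyl groups already stand where C7a, C3a, C7 and C5 need them, so the whole substitution pattern of the benzo ring can be bought.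

## Logic of the disconnections

10 back to 9. Only the formyl group is changed; it is taken back to its 1,3-dioxolane, so the bonds concerned are the two acetal C–O bonds. The reason is that a free aryl aldehyde would condense with the ketone enolate that the ring-forming step requires. There is no gain in skeletal simplicity, but the cost is a single mild step. The forward step must be an acid hydrolysis gentle enough to leave four aryl methyl ethers and the furan untouched.

9 back to 4 and 7. The furan ring is opened at C3–C3a and at O1–C7a. Cutting there turns O1–C2=C3 into the enolate of 4 and turns C3a and C7a into the iodide and triflate carbons of 7. This removes the only ring that has to be made and splits the molecule into pieces of 12 and 11 carbons. It also removes all doubt about the benzo ring, which is carried intact in 7. The forward step must put carbon on the iodide carbon before oxygen on the triflate carbon, form one enolate only, and tolerate an acetal and a sulfonate under basic conditions; 8 is the expected intermediate between the two bond formations.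

7 back to 6 and then to 5. These are two functional-group disconnections: the acetal C–O bonds (7 to 6) and the S–O bond of the sulfonate (6 to 5). The sulfonate is installed first because a para-hydroxybenzaldehyde is a poor substrate for acetalisation and its acetal is acid-labile, whereas the sulfonate makes the aldehyde more electrophilic and is stable to acid. The gain is arrival at commercial 5, which holds every substituent of the benzo ring in the right place. The forward steps must sulfonylate a phenol flanked by two ortho substituents and acetalise without solvolysing the sulfonate.

4 back to 1 and 2. The bond between the carbonyl carbon and the CH2 of the ethyl group is cut. 1 supplies the aryl carbon at the carboxylic acid oxidation level, so addition of 2 gives the ketone oxidation level directly through 3, with no separate redox step. Both pieces are commercial. The forward step needs a single addition to the nitrile and clean hydrolysis of 3.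

## Other disconnections considered

Alternative 1: The cut is at C3–CH3 and at C2–C1' on an intact benzofuran.
- Forward key step: 2-(7-methoxybenzofuran-5-yl)-1,3-dioxolane (A1) would be lithiated at C2 and added to 2-(3,4,5-trimethoxyphenyl)-4,4,5,5-tetramethyl-1,3,2-dioxaborolane (A2). Methyl trifluoromethanesulfonate (A3) would then alkylate C3 of the borate formed from A1 and A2 while the aryl group shifts from boron to C2 on the face opposite the incoming methyl. The product would be 2-[5-(1,3-dioxolan-2-yl)-7-methoxy-3-methyl-2-(3,4,5-trimethoxyphenyl)-2,3-dihydrobenzofuran-2-yl]-4,4,5,5-tetramethyl-1,3,2-dioxaborolane (A4), racemic, aryl trans to methyl.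
- In its favour: both the C2 aryl group and the C3 alkyl group are introduced late and can be varied freely, since A2 is an ordinary arylboronic ester. No transition metal is needed. The stereospecific anti addition is of no concern because both stereocentres of A4 are erased on aromatisation.
- Against it here: the furan ring is not built at all, so A1 must first be made from a vanillin derivative in several steps. C3 of a benzofuran is a much weaker nucleophile than C3 of an indole, the class for which electrophile-triggered 1,2-metallate shifts are best established, so methylation of a pinacol oxygen by A3 or simple return of A1 on work-up could compete. A4 is at the wrong oxidation level; oxidative removal of boron and dehydration are still required before the aldehyde is released.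
- Comparison: structurally the chosen plan makes the ring and places both substituents in one step from 4 and 7, while this route decorates a ring that has to be made beforehand. Mechanistically a polar 1,2-shift on boron at low temperature with a strong alkylating agent stands against a palladium-catalysed domino coupling. In steps it is expected to need about seven against five. It is the better plan for making C2 and C3 analogues and for avoiding palladium. It is the equal of the chosen plan in regiochemical certainty, since C2 lithiation of a benzofuran is unambiguous.

Alternative 2: The cut runs through the benzo ring at C7–C6, C5–C4 and C4–C3a, so the benzo ring is built on a preformed furan.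
- Forward key step: pentacarbonyl{methoxy[4-methyl-5-(3,4,5-trimethoxyphenyl)furan-2-yl]methylidene}chromium (A5), a carbene complex of zerovalent chromium, would be heated with 3,3-diethoxyprop-1-yne (A6). Alkyne insertion, insertion of one carbonyl ligand, electrocyclic closure onto furan C3 and tautomerisation (Dötz benzannulation) would give 5-(diethoxymethyl)-7-methoxy-3-methyl-2-(3,4,5-trimethoxyphenyl)benzofuran-4-ol (A7).
- In its favour: the carbene methoxy group becomes the C7 methoxy group, and the substituted carbon of A6 ends up next to the carbonyl-derived carbon, which places the masked formyl group at C5. The pattern is therefore fixed by the mechanism, and three C–C bonds form in one step.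
- Against it here: the carbonyl-derived C4 hydroxyl group is not in the target and would have to be removed through its triflate and a reduction. Chromium is used in stoichiometric amount. A7 is an easily oxidised hydroquinone monoether. The 2-aryl-3-methylfuran behind A5 needs its own synthesis.
- Comparison: structurally this route constructs an arene whose substitution pattern the chosen plan simply buys in 5. Mechanistically a stoichiometric organometallic cascade stands against a catalytic one. In steps it is expected to need about eight against five. It is the better plan in the number of skeletal bonds formed in the key step (three against two). It is the equal of the chosen plan in regiochemical reliability, and it needs no pair of differentiated leaving groups.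

Alternative 3: The cut is at C3–C3a and O1–C2, as in the biosynthesis.
- Forward key step: one-electron oxidation of a mixture of (E)-isoeugenol (A8) and 4-[(E)-prop-1-enyl]-2,6-dimethoxyphenol (A9) would join the side-chain carbon next to the methyl group of A9 to the free ortho carbon of A8. The phenol oxygen of A8 would then add to the quinone methide carbon, giving trans-2-(4-hydroxy-3,5-dimethoxyphenyl)-7-methoxy-3-methyl-5-[(E)-prop-1-enyl]-2,3-dihydrobenzofuran (A10), racemic. O-Methylation of the free phenol of A10 would be followed by oxidative cleavage of the propenyl group to the aldehyde and dehydrogenation of the dihydrofuran.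
- In its favour: both phenols are cheap, no protecting group and no precious metal are needed, and the trans selectivity is irrelevant because the stereocentres are removed later. A9 cannot couple at its ring ortho positions, which biases it toward the required side-chain coupling.
- Against it here: cross-coupling must compete with homo-coupling of each phenol, and nothing in either substrate enforces the cross-pairing, so a mixture of dimers that is hard to separate is expected. The later oxidations must discriminate between the propenyl alkene, the electron-rich rings and, after aromatisation, the furan C2=C3 bond.
- Comparison: structurally this route forms the same C3–C3a bond as the chosen plan but makes O1–C2 in place of O1–C7a, and it carries the formyl carbon as a propenyl group. Mechanistically radical pairing without substrate control stands against a coupling whose regiochemistry is fixed by the iodide and triflate of 7. In step count it is the better plan, four operations against five, and it is also better in reagent cost. The chosen plan is preferred because each of its steps has a single expected product.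

Key step: step 4

## Route

Remark on the chemistry: in 7 the triflate carbon becomes C7a, the iodide carbon C3a, the methoxy carbon C7 and the acetal carbon C5 of 10. The phenol is triflated before the aldehyde is acetalised. The ketone is made in one step from a nitrile, which saves the oxidation that an aldehyde route would need.

Step 1
Reactants: 1 3,4,5-trimethoxybenzonitrile; 2 ethylmagnesium bromide
Product: 4 1-(3,4,5-trimethoxyphenyl)propan-1-one, via bromomagnesium ketimine 3 (not isolated)
Conditions: EtMgBr (1.5 equiv), CuBr (2 mol %), THF, 0 °C to reflux; then 2 M aq HCl, rt
Reagents that add atoms: water, O
Why: Grignard addition to an aryl nitrile, in its copper-catalysed variant; the bromomagnesium ketimine 3 does not accept a second equivalent of 2, so no tertiary alcohol can form, and aqueous acid hydrolyses the C=N bond to the ketone while the methoxy groups stay inert.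

Step 2
Reactants: 5 5-iodovanillin (4-hydroxy-3-iodo-5-methoxybenzaldehyde)
Product: 6 4-formyl-2-iodo-6-methoxyphenyl trifluoromethanesulfonate
Conditions: Tf2O (1.2 equiv), pyridine (3 equiv), CH2Cl2, 0 °C to rt
Reagents that add atoms: trifluoromethanesulfonic anhydride, O=S(=O)(OS(=O)(=O)C(F)(F)F)C(F)(F)F
Why: O-sulfonylation of a phenol with triflic anhydride and pyridine; the phenol oxygen is the only nucleophile present and the reagent is reactive enough for a phenol with two ortho substituents. Triflating first avoids an acid-labile para-hydroxybenzaldehyde acetal later.

Step 3
Reactants: 6 4-formyl-2-iodo-6-methoxyphenyl trifluoromethanesulfonate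
Product: 7 4-(1,3-dioxolan-2-yl)-2-iodo-6-methoxyphenyl trifluoromethanesulfonate
Conditions: HOCH2CH2OH (3 equiv), p-TsOH·H2O (5 mol %), toluene, reflux, Dean–Stark; aq NaHCO3 wash
Reagents that add atoms: ethylene glycol, OCCO
Why: Acid-catalysed acetalisation with azeotropic removal of water; the electron-withdrawing triflate makes the aldehyde more electrophilic than in 5, and aryl triflates and aryl iodides tolerate Brønsted acid. A basic wash and base-washed silica should keep the dioxolane intact.

Step 4
Reactants: 4 1-(3,4,5-trimethoxyphenyl)propan-1-one; 7 4-(1,3-dioxolan-2-yl)-2-iodo-6-methoxyphenyl trifluoromethanesulfonate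
Product: 9 2-[7-methoxy-3-methyl-2-(3,4,5-trimethoxyphenyl)benzofuran-5-yl]-1,3-dioxolane, via alpha-aryl ketone triflate 8 (not isolated)
Conditions: Pd2(dba)3 (2.5 mol %), Xantphos (6 mol %), Cs2CO3 (2.5 equiv), 4 (1.2 equiv), toluene, 110 °C, argon
Reagents that add atoms: none
Why: This is a domino palladium-catalysed ketone alpha-arylation and intramolecular O-arylation, the known benzofuran annulation of enolisable ketones with 1,2-dihaloarenes, applied here to an ortho-iodoaryl triflate. Zerovalent palladium on Xantphos should insert into the C–I bond of 7 much faster than into the C–OTf bond; the caesium enolate of 4 then displaces iodide on divalent palladium, and C–C reductive elimination forms C3–C3a to give 8. The doubly activated alpha-hydrogen of 8 is more acidic than that of 4, so Cs2CO3 enolises 8 again; insertion into the neighbouring C–OTf bond and binding of the enolate oxygen give a six-membered oxapalladacycle, and C–O reductive elimination forms O1–C7a. The furan ring is thus closed as a five-membered ring by intramolecular O-arylation of the enolate, the palladacycle contracting by one atom as the metal leaves, and the aromaticity gained makes the closure irreversible. No stereocentre remains, because the one in 8 is erased by enolisation. The step needs carbon at the iodide carbon and oxygen at the triflate carbon, which the reactivity order iodide before triflate toward zerovalent palladium secures, and 4 has one enolisable position only, so a single enolate forms. It also needs the formyl group kept out of the enolate chemistry, which the dioxolane secures, and an intact triflate until the second insertion, which the mild and poorly soluble base Cs2CO3 in toluene and the electron-rich ring of 7 should secure.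

Step 5
Reactants: 9 2-[7-methoxy-3-methyl-2-(3,4,5-trimethoxyphenyl)benzofuran-5-yl]-1,3-dioxolane
Product: 10 ocophyllal B (7-methoxy-3-methyl-2-(3,4,5-trimethoxyphenyl)benzofuran-5-carbaldehyde)
Conditions: 1 M aq HCl, THF, rt
Reagents that add atoms: water, O
Why: Acid-catalysed hydrolysis of a benzylic dioxolane; aryl methyl ethers and the benzofuran are stable to dilute aqueous acid at room temperature, and excess water drives the equilibrium to the conjugated aryl aldehyde.

## Compound list

1 | 3,4,5-trimethoxybenzonitrile | COc1cc(C#N)cc(OC)c1OC | starting material
2 | ethylmagnesium bromide | CC[Mg]Br | starting material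
3 | N-(bromomagnesio)-1-(3,4,5-trimethoxyphenyl)propan-1-imine | CCC(=N[Mg]Br)c1cc(OC)c(OC)c(OC)c1 | intermediate
4 | 1-(3,4,5-trimethoxyphenyl)propan-1-one | CCC(=O)c1cc(OC)c(OC)c(OC)c1 | intermediate
5 | 5-iodovanillin (4-hydroxy-3-iodo-5-methoxybenzaldehyde) | COc1cc(C=O)cc(I)c1O | starting material
6 | 4-formyl-2-iodo-6-methoxyphenyl trifluoromethanesulfonate | COc1cc(C=O)cc(I)c1OS(=O)(=O)C(F)(F)F | intermediate
7 | 4-(1,3-dioxolan-2-yl)-2-iodo-6-methoxyphenyl trifluoromethanesulfonate | COc1cc(C2OCCO2)cc(I)c1OS(=O)(=O)C(F)(F)F | intermediate
8 | 4-(1,3-dioxolan-2-yl)-2-methoxy-6-[1-oxo-1-(3,4,5-trimethoxyphenyl)propan-2-yl]phenyl trifluoromethanesulfonate (racemic) | COc1cc(C2OCCO2)cc(C(C)C(=O)c2cc(OC)c(OC)c(OC)c2)c1OS(=O)(=O)C(F)(F)F | intermediate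
9 | 2-[7-methoxy-3-methyl-2-(3,4,5-trimethoxyphenyl)benzofuran-5-yl]-1,3-dioxolane | COc1cc(-c2oc3c(OC)cc(C4OCCO4)cc3c2C)cc(OC)c1OC | intermediate
10 | ocophyllal B (7-methoxy-3-methyl-2-(3,4,5-trimethoxyphenyl)benzofuran-5-carbaldehyde) | COc1cc(-c2oc3c(OC)cc(C=O)cc3c2C)cc(OC)c1OC | target

## Step count and least certain steps

Total step count: 5. Longest linear sequence: 4 steps (5 to 6 to 7 to 9 to 10); the ketone branch (1 and 2 to 4) is one step.

Step 4 (key step). The most likely failure is a stall after the first coupling. Insertion of zerovalent palladium into the C–OTf bond of 8 may be slow, because that carbon is flanked by a methoxy group and a branched alkyl group on an electron-rich ring. During a long reaction at 110 °C the triflate may then be cleaved at sulfur by carbonate or enolate, so that the ring oxygen can no longer be delivered by O-arylation. A second C-arylation of 8 by another molecule of 7 is a lesser risk. The fallback closes the ring stepwise, with the ring oxygen coming from the phenol and O1–C2 made last instead of O1–C7a. It sets out from 4 and 7. The C-arylation alone is run under milder conditions (Pd2(dba)3, Xantphos, K3PO4, toluene, 80 °C) and 8 is isolated. Et4NOH in aqueous dioxane at room temperature then cleaves the S–O bond of the aryl triflate to give 2-[5-(1,3-dioxolan-2-yl)-2-hydroxy-3-methoxyphenyl]-1-(3,4,5-trimethoxyphenyl)propan-1-one (F1). Warming F1 with 2 M aq HCl in THF should add the phenol to the ketone, dehydrate the hemiketal to the furan and hydrolyse the dioxolane in the same operation, so the fallback comes back to the route at 10. Hydroxide cleavage of aryl triflates and acid cyclodehydration of 2-hydroxybenzyl ketones to benzofurans are both known reactions.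

Step 1. The nitrile is deactivated by three donor groups, so addition may be incomplete, hydride transfer from the ethyl Grignard reagent may compete, and hydrolysis of 3 may be slow. The fallback changes the oxidation level of the electrophile. It sets out from 2 and adds it to commercial 3,4,5-trimethoxybenzaldehyde (F2) in THF at 0 °C, followed by a 1 M aq HCl quench. Addition to F2 is fast and should give 1-(3,4,5-trimethoxyphenyl)propan-1-ol (F3), racemic. Oxidation of F3 with MnO2 in CH2Cl2 at room temperature, a standard oxidation of a benzylic alcohol, brings the fallback back to the route at 4, at the cost of one more step.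

Step 3. Acetalisation may stop short of completion, the sulfonate may be lost by solvolysis in hot acidic glycol, or the dioxolane may revert during work-up. The fallback reverses the order of the two operations and uses a non-acidic triflation. It sets out from 5, which is acetalised with ethylene glycol, HC(OEt)3 and catalytic p-TsOH in toluene at 60 °C and quenched with Et3N, to give 4-(1,3-dioxolan-2-yl)-2-iodo-6-methoxyphenol (F4). F4 is triflated at once with PhNTf2, Et3N and DMAP in CH2Cl2 at room temperature, which brings the fallback back to the route at 7.

## Further compounds

F1 | step 4 | 2-[5-(1,3-dioxolan-2-yl)-2-hydroxy-3-methoxyphenyl]-1-(3,4,5-trimethoxyphenyl)propan-1-one (racemic) | COc1cc(C2OCCO2)cc(C(C)C(=O)c2cc(OC)c(OC)c(OC)c2)c1O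
F2 | step 1 | 3,4,5-trimethoxybenzaldehyde (purchased for the fallback) | COc1cc(C=O)cc(OC)c1OC
F3 | step 1 | 1-(3,4,5-trimethoxyphenyl)propan-1-ol (racemic) | CCC(O)c1cc(OC)c(OC)c(OC)c1
F4 | step 3 | 4-(1,3-dioxolan-2-yl)-2-iodo-6-methoxyphenol | COc1cc(C2OCCO2)cc(I)c1O
A1 | alternative 1 | 2-(7-methoxybenzofuran-5-yl)-1,3-dioxolane | COc1cc(C2OCCO2)cc2ccoc12
A2 | alternative 1 | 2-(3,4,5-trimethoxyphenyl)-4,4,5,5-tetramethyl-1,3,2-dioxaborolane | COc1cc(B2OC(C)(C)C(C)(C)O2)cc(OC)c1OC
A3 | alternative 1 | methyl trifluoromethanesulfonate | COS(=O)(=O)C(F)(F)F
A4 | alternative 1 | 2-[5-(1,3-dioxolan-2-yl)-7-methoxy-3-methyl-2-(3,4,5-trimethoxyphenyl)-2,3-dihydrobenzofuran-2-yl]-4,4,5,5-tetramethyl-1,3,2-dioxaborolane (racemic, aryl trans to methyl, one enantiomer drawn) | COc1cc(C2OCCO2)cc2c1O[C@](B1OC(C)(C)C(C)(C)O1)(c1cc(OC)c(OC)c(OC)c1)[C@H]2C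
A5 | alternative 2 | pentacarbonyl{methoxy[4-methyl-5-(3,4,5-trimethoxyphenyl)furan-2-yl]methylidene}chromium | COC(c1cc(C)c(-c2cc(OC)c(OC)c(OC)c2)o1)=[Cr](=C=O)(=C=O)(=C=O)(=C=O)=C=O
A6 | alternative 2 | 3,3-diethoxyprop-1-yne | C#CC(OCC)OCC
A7 | alternative 2 | 5-(diethoxymethyl)-7-methoxy-3-methyl-2-(3,4,5-trimethoxyphenyl)benzofuran-4-ol | CCOC(OCC)c1cc(OC)c2oc(-c3cc(OC)c(OC)c(OC)c3)c(C)c2c1O
A8 | alternative 3 | (E)-isoeugenol (2-methoxy-4-[(E)-prop-1-enyl]phenol) | C/C=C/c1ccc(O)c(OC)c1
A9 | alternative 3 | 4-[(E)-prop-1-enyl]-2,6-dimethoxyphenol | C/C=C/c1cc(OC)c(O)c(OC)c1
A10 | alternative 3 | trans-2-(4-hydroxy-3,5-dimethoxyphenyl)-7-methoxy-3-methyl-5-[(E)-prop-1-enyl]-2,3-dihydrobenzofuran (racemic, one enantiomer drawn) | C/C=C/c1cc(OC)c2O[C@H](c3cc(OC)c(O)c(OC)c3)[C@@H](C)c2c1
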